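At 20.0 d the oak flask, with more G than ash or larch, leaves 3 percentage points of its charge outside L and Q, while the ash flask adds up to 101%. With 1.5 points on each reading, that leftover may be a leak to Z or may be scatter. So we ask how much G moves the share of L in L + Q, the selectivity to L.

| flask | E | D | G | remark | time |
|---|---|---|---|---|---|
| ash | 0.50 M | 0.25 M | 0.0057 M | run made earlier |  |
| larch | 0.50 M | 0.25 M | 0.030 M | run made earlier |  |
| oak | 0.50 M | 0.25 M | 0.16 M | run made earlier |  |
| beta | 0.50 M | 0.250 M | 0.00600 M |  | 25 d |
| eta | 0.50 M | 0.250 M | 0.0150 M |  | 25 d |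
| zeta | 0.50 M | 0.250 M | 0.0500 M |  | 25 d |
| gamma | 0.50 M | 0.250 M | 0.150 M |  | 25 d |

- ash (time / d: L / %, Q / %): 1.25: 34, 51; 2.50: 39, 56; 5.00: 40, 59; 10.0: 38, 64; 20.0: 31, 70
- larch (time / d: L / %, Q / %): 1.25: 36, 49; 2.50: 39, 56; 5.00: 41, 62; 10.0: 32, 63; 20.0: 29, 70
- oak (time / d: L / %, Q / %): 1.25: 35, 51; 2.50: 41, 54; 5.00: 41, 57; 10.0: 38, 62; 20.0: 29, 68

(readings scatter by 1.5 percentage points)

- the earlier runs were read with a standard deviation of 1.5 percentage points
- on the list of suspects stand: L <-> Q; D -> Q; D + G -> Z; D <-> X; E <-> D; E -> L
- "hardly changes" means that all values lie within two and a half points (for a concentration: within two and a half percent of the largest)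

- share of L in all that became L or Q for beta, eta, zeta, gamma, in this order
- how the row runs (falls all the way / hardly changes / falls, then rises / rises, then falls / rises all the way)

We work in powers of ten and draw the share at 20.0 d against log10[G]. The ash flask reads 30.7%, the larch flask 29.3% and the oak flask 29.9%.

The curve starts with slope −0.0281 and goes on from larch with 0.0122. That first step is 1.4 points in the share against 1.5 points on a reading, so we draw no knee.

One line through ash and oak gives the G-order of the share, the slope of log10(share) against log10[G], read like a reaction order: −0.00788. That slope is a reading, since ash and oak differ by 0.8 points against 1.5 points on a reading.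

Now the level. The three runs pooled fall from 40.7% at 5.00 d to 30.0% at 20.0 d, which is 0.0204 d⁻¹. Carried on to 25 d, this puts our row at 27.1%.

From beta to gamma, [G] spans 1.40 decades. Our slope therefore shifts the row by −0.69 points, inside the band of the question.

The forecast says “G changes nothing”. It gives 27.5%, 27.5%, 27.5% and 27.5%, which stands above our level, and its row hardly changes.

    L ⇌ Q (K = 3.30, k = 3.10 × 10⁻⁵ min⁻¹)
    D → Q (k = 0.0190 min⁻¹)
    D + G → Z (k = 0.00370 M⁻¹ min⁻¹)
    D ⇌ X (K = 23.0, k = 1.70 × 10⁻⁴ min⁻¹)
    E ⇌ D (K = 0.140, k = 3.80 × 10⁻⁴ min⁻¹)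
    E → L (k = 5.50 × 10⁻⁴ min⁻¹)

The flask gives 28.5%, 28.5%, 28.5% and 28.6%, so the row hardly changes. Against the band of the question, the passing of D + G into Z makes no difference to the share in gamma. The G-order of the share, −0.00788 as a reading on the earlier runs, is 0.00109 on this row from beta to gamma. The same slope taken on Z from beta to gamma at 25.0 d is 0.993, so Z follows [G] in proportion, and in gamma it stands at 1.52%.

All runs were computed for substances that don't exist.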